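Remark on numbering and supply: the terpenoid carbons are numbered C1 (OCH2) to C7 (C6=C7 is the alkene), O1 is the ring oxygen between C2 and C5, and O7 is the coumarin oxygen. Compounds 1, 2, 6 (isofraxidin) and 12 are taken as purchased.

## Structural features

The target is an alkyl aryl ether of isofraxidin: a 2H-chromen-2-one with methoxy groups at C6 and C8 and, at O7 between them, a C10 monoterpenoid unit. In that unit C1 is the OCH2 carbon and the oxolane ring is O1–C2–C3–C4–C5. C2 carries C1, C3 is a fully substituted carbinol (methyl, hydroxyl), C4 is a methylene and C5 carries the 2-methylprop-1-enyl group (C6=C7). There are three stereocentres: C2 (S) and C3 (R) are contiguous, and C5 (R) is 1,3 to C3 and lies across O1 from C2. The C1 side chain and the C3 methyl are on one ring face; the C3 hydroxyl and the C5 alkenyl group are on the other (2,5-trans; hydroxyl and alkenyl 3,5-cis). The fragile groups are these: C5–O1 is an allylic ether that can ionize to a 1,1-dimethylallyl cation under acid, C6=C7 is the most electron-rich π bond and would be attacked first by any oxidant, the tertiary alcohol can dehydrate, and the coumarin lactone is sensitive to hydroxide, ozone and hydride reagents. The real difficulty is the remote centre C5 in a 2,5-trans oxolane, which has no thermodynamic bias and must be related to C2/C3. A second difficulty is that the C3 carbinol cannot come from methyl addition to a ring ketone, since the nucleophile would enter anti to the C2 substituent and give the C3 epimer. The key step exploits the fact that, without C6, C5 (bonded to O1 and H) is an acetal carbon: the ring is a disguised 2-deoxy-3-C-methylpentofuranose whose anomeric carbon is C5 and whose C3 oxygen lies on the face that the alkenyl group must occupy.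

## Logic of the disconnections

14 is cut at the exocyclic C5–C6 bond, which leads back to 11 and 12 through the C5=O1 oxocarbenium ion 13. In one sentence, the route is the addition of the 2-methylprop-1-enyl nucleophile 12 to the cyclic oxocarbenium ion 13 generated from 11, which already carries the coumarin. The reason for cutting here is that C5, the centre hardest to reach, is then made in the same step that brings in the sensitive alkene, and that step is the last one. The gain is large: 14 (three stereocentres, allylic ether, alkene) becomes 11 (two contiguous stereocentres, no alkene, C5 at the acetal level) plus a purchased reagent. The demand on the forward step is attack on 13 from the face of the C3 oxygen, transfer of the alkenyl group through its boron-bearing carbon, and conditions that do not re-ionize C5–O1 of 14.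

11 is cut at the C5–OAc bond to give 10. This only supplies a leaving group that ionizes at low temperature. The demand is acylation of the hemiacetal hydroxyl without touching the tertiary C3 hydroxyl.

10 is cut at O1–C5 (hemiacetal bond) and at the C3–OH bond (oxygen from water), which leads through 9 and 8 back to 7. The anti arrangement of the oxygens on C2 and C3 corresponds to anti addition of two oxygens across an E-configured C2=C3 bond: the epoxide oxygen stays on C2 and becomes O1, and water enters at C3 with inversion. The gain is that the ring and both remaining stereocentres collapse into one epoxide and a masked aldehyde, with no protecting group, because the aryl ether at C1 leaves the furanose as the only possible hemiacetal. The demand is that water opens the epoxide at C3 and not at C2, and with inversion.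

7 is cut at the O7–C1 bond to give 5 and 6. A primary carbinol next to an epoxide is a good partner for etherification, and joining the coumarin early makes it serve as the only blocking group on the C1 oxygen. The demand is coupling of a phenol with two ortho substituents without opening the epoxide.

5 is cut at both epoxide C–O bonds (C2–O and C3–O) to give 4. A primary E-allylic alcohol is the ideal substrate for a catalytic asymmetric epoxidation, so C2 and C3 are set together in the only step that needs an external source of chirality. The demand is E geometry in 4 and the correct tartrate enantiomer.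

4 is cut at C2=C3 after adjustment of the oxidation level at C1: back to 3 and then to 1 and 2. The demand is the E isomer of 3, obtained pure by separation.

## Other disconnections considered

Alternative 1: This is the plan that comes to mind first. The cut is O7–C1, made last, and before it the ring bond O1–C2. In the forward direction the diol (2E,5R)-3,7-dimethylocta-2,6-diene-1,5-diol A3, from an enantioselective vinylogous aldol addition to 3-methylbut-2-enal, would be epoxidized (Katsuki–Sharpless, D-(−)-tartrate) to the epoxy diol A2. The C5 hydroxyl of A2 would open the epoxide at C2 in a 5-endo closure to give the oxolane methanol A1, and A1 would be coupled with 6 by a Mitsunobu reaction. The chosen plan is preferred on three grounds. First, in this alternative C5 rests on a second, unrelated asymmetric catalyst, so the three centres are not relayed from one another. Second, the ring closure must take place at C2, the epoxide carbon deactivated by the C1 oxygen, in competition with Payne migration of the free C1 hydroxyl and with ionization at tertiary C3. Third, the electron-rich C6=C7 bond, itself part of a secondary allylic alcohol, must survive the epoxidation, whereas the chosen route introduces it after all oxidations.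

Alternative 2: The cut is O1–C5 with C5 as an allyl terminus. The forward key step would be an intramolecular Tsuji–Trost etherification of the diol carbonate A4 with a zerovalent palladium catalyst (Pd2(dba)3 and a chiral diphosphine), the C2 hydroxyl attacking the less substituted end of a 1,1-dimethylallyl palladium complex. Such a complex exchanges its two faces through the σ-bonded form at the gem-dimethyl terminus, so C5 would be fixed only by the match of ligand and substrate. A 2,5-disubstituted oxolane offers little intrinsic bias. A4 also needs the C2/C3 diol to be made in a chain that already holds a second alkene, which costs steps. The chosen plan takes C5 from the substrate and is shorter.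

Alternative 3: The cut is O1–C2 together with the C1–O bond. The forward key step would be a Mukaiyama aerobic oxidative cyclization of the dienediol A5 with a divalent cobalt bis(1,3-diketonate) such as Co(acac)2 under O2, which should give the 2,5-trans oxolane methanol A1 directly; Mitsunobu coupling with 6 would follow. The 2,5-trans preference of this reaction is attractive. However, the tertiary C3 hydroxyl of A5 is placed for the same 5-exo closure onto the more electron-rich C6=C7 bond, so chemoselectivity is doubtful. The anti-1,3-diol A5 needs two unrelated stereocentres, the effect of the quaternary allylic C3 on the C2 configuration is not secure, and the route ends with the same late etherification as Alternative 1.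

Key step: step 7

## Route

Step 1
Reactants: 1 4,4-dimethoxybutan-2-one; 2 triethyl phosphonoacetate
Product: 3 ethyl (2E)-5,5-dimethoxy-3-methylpent-2-enoate
Conditions: NaH, THF, 0 °C → 50 °C; chromatography to remove the minor 2Z isomer
Reagents that add atoms: none
Why: Horner–Wadsworth–Emmons olefination of the methyl ketone; the ester should end up trans to the larger CH2CH(OMe)2 arm (2E major), the stabilized phosphonate anion is too weakly basic to eliminate methanol from the β-acetal, and the 2Z isomer is removed because only the E geometry leads to the anti C2/C3 oxygen pattern.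

Step 2
Reactants: 3 ethyl (2E)-5,5-dimethoxy-3-methylpent-2-enoate
Product: 4 (2E)-5,5-dimethoxy-3-methylpent-2-en-1-ol
Conditions: iBu2AlH (2.2 equiv), CH2Cl2, −78 → 0 °C; aqueous potassium sodium tartrate work-up
Reagents that add atoms: none
Why: Low-temperature 1,2-reduction of the conjugated ester (DIBAL-H reduction) gives the primary allylic alcohol; the acetal and the alkene geometry are not affected.

Step 3
Reactants: 4 (2E)-5,5-dimethoxy-3-methylpent-2-en-1-ol
Product: 5 [(2S,3S)-3-(2,2-dimethoxyethyl)-3-methyloxiran-2-yl]methanol
Conditions: Ti(OiPr)4 (10 mol %), L-(+)-diethyl tartrate (12 mol %), t-BuOOH (2 equiv), 4 Å molecular sieves, CH2Cl2, −20 °C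
Reagents that add atoms: tert-butyl hydroperoxide, CC(C)(C)OO
Why: Katsuki–Sharpless asymmetric epoxidation of a primary E-3-methylallylic alcohol; the L-(+)-tartrate complex of tetravalent titanium delivers oxygen to the face that gives the (2S,3S)-epoxide (the sense known for geraniol-type substrates), so C2 and C3 are set together by the catalyst, and the acetal tolerates the mild titanium alkoxide.

Step 4
Reactants: 5 [(2S,3S)-3-(2,2-dimethoxyethyl)-3-methyloxiran-2-yl]methanol; 6 isofraxidin (7-hydroxy-6,8-dimethoxy-2H-chromen-2-one)
Product: 7 7-{[(2S,3S)-3-(2,2-dimethoxyethyl)-3-methyloxiran-2-yl]methoxy}-6,8-dimethoxy-2H-chromen-2-one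
Conditions: PPh3, diisopropyl azodicarboxylate, THF, 0 °C → rt
Reagents that add atoms: none
Why: Mitsunobu etherification; the acidic 7-hydroxyl of 6 displaces the oxyphosphonium group at primary C1 by SN2, no stereocentre is touched and the epoxide survives the neutral conditions, and the aryl ether installed here later forces the hemiacetal into the furanose form.

Step 5
Reactants: 7 7-{[(2S,3S)-3-(2,2-dimethoxyethyl)-3-methyloxiran-2-yl]methoxy}-6,8-dimethoxy-2H-chromen-2-one
Product: 10 7-{[(2S,3R)-3,5-dihydroxy-3-methyloxolan-2-yl]methoxy}-6,8-dimethoxy-2H-chromen-2-one (both anomers), via diol acetal 8 (not isolated), via dihydroxy aldehyde 9 (not isolated)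
Conditions: HClO4 (0.2 M in H2O)–THF 1:1, 0 °C → rt; NaHCO3 quench
Reagents that add atoms: water, O
Why: Acid-catalysed epoxide hydrolysis, acetal hydrolysis and hemiacetal closure in one flask; water should attack the protonated epoxide at tertiary C3 from the side opposite the leaving oxygen (inversion, 3S → 3R) while the C2–O bond is untouched (2S), and the freed C5 aldehyde of 9 is captured by the C2 hydroxyl, the only one that can form a five-membered ring, the new C5 centre being an inconsequential anomeric mixture.

Step 6
Reactants: 10 7-{[(2S,3R)-3,5-dihydroxy-3-methyloxolan-2-yl]methoxy}-6,8-dimethoxy-2H-chromen-2-one (both anomers)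
Product: 11 (4R,5S)-5-{[(6,8-dimethoxy-2-oxo-2H-chromen-7-yl)oxy]methyl}-4-hydroxy-4-methyloxolan-2-yl acetate (both anomers)
Conditions: Ac2O (1.2 equiv), pyridine, CH2Cl2, 0 °C
Reagents that add atoms: acetic anhydride, CC(=O)OC(C)=O
Why: Selective O-acylation of the hemiacetal hydroxyl, which is far more reactive than the hindered tertiary C3 hydroxyl when no nucleophilic catalyst is present, gives the anomeric acetate as the leaving group for ionization; C2 and C3 are untouched.

Step 7
Reactants: 11 (4R,5S)-5-{[(6,8-dimethoxy-2-oxo-2H-chromen-7-yl)oxy]methyl}-4-hydroxy-4-methyloxolan-2-yl acetate (both anomers); 12 potassium trifluoro(2-methylprop-1-en-1-yl)borate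
Product: 14 7-{[(2S,3R,5R)-3-hydroxy-3-methyl-5-(2-methylprop-1-en-1-yl)oxolan-2-yl]methoxy}-6,8-dimethoxy-2H-chromen-2-one (target), via oxocarbenium ion 13 (not isolated)
Conditions: 12 (2.5 equiv), BF3·OEt2 (2.5 equiv), CH2Cl2–MeCN 4:1, −40 → −10 °C; cold aqueous NaHCO3 quench
Reagents that add atoms: none
Why: BF3·OEt2 abstracts fluoride from 12 to give the Lewis-acidic alkenyldifluoroborane and KBF4; the borane ionizes the anomeric acetate of 11 to the oxocarbenium ion 13, paired with an acetoxy(alkenyl)difluoroborate, and the alkenyl group is transferred to C5 through its boron-bearing carbon, the charge developing at tertiary C7 being relieved by loss of boron so that the double bond ends at C6=C7. The closest known reaction type is the Lewis acid-promoted C-glycosylation of furanosyl donors and mixed acetals with potassium alkenyl- and alkynyltrifluoroborates, itself a case of nucleophilic substitution of 2-deoxyfuranosyl acetates through oxocarbenium ions. The step closes no ring (the oxolane was closed in step 5 by hemiacetal formation); it forms the exocyclic C5–C6 bond. The new stereocentre C5 is controlled by C3: in the envelope conformer of 13 with C3 as the flap, the C3 oxygen is pseudoaxial (electrostatic stabilization of the cation) and the methyl pseudoequatorial, and the nucleophile attacks C5 on the inside face of the envelope, cis to the C3 oxygen, which leads to a staggered product. The aryloxymethyl group at C2 lies on the opposite face, so the same trajectory is also the 2,5-trans one, as in the 2-deoxyribofuranosyl series; if the free C3 hydroxyl binds the alkenylborane, delivery from that oxygen is again to the cis face. The step needs face selectivity at C5 (secured as described), transfer at the boron-bearing carbon (secured by the tertiary β-carbon C7) and substitution in preference to loss of a proton from C4 of 13 (secured by low temperature and the nucleophilic borate partner). C2 (S) and C3 (R) are not touched, and C5 should become R.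

## Compound list

1 | 4,4-dimethoxybutan-2-one | CC(=O)CC(OC)OC | starting material
2 | triethyl phosphonoacetate | CCOC(=O)CP(=O)(OCC)OCC | starting material
3 | ethyl (2E)-5,5-dimethoxy-3-methylpent-2-enoate | CCOC(=O)/C=C(\C)CC(OC)OC | intermediate
4 | (2E)-5,5-dimethoxy-3-methylpent-2-en-1-ol | OC/C=C(\C)CC(OC)OC | intermediate
5 | [(2S,3S)-3-(2,2-dimethoxyethyl)-3-methyloxiran-2-yl]methanol | OC[C@@H]1O[C@@]1(C)CC(OC)OC | intermediate
6 | isofraxidin (7-hydroxy-6,8-dimethoxy-2H-chromen-2-one) | COc1cc2ccc(=O)oc2c(OC)c1O | starting material
7 | 7-{[(2S,3S)-3-(2,2-dimethoxyethyl)-3-methyloxiran-2-yl]methoxy}-6,8-dimethoxy-2H-chromen-2-one | COc1cc2ccc(=O)oc2c(OC)c1OC[C@@H]1O[C@@]1(C)CC(OC)OC | intermediate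
8 | 7-{[(2S,3R)-2,3-dihydroxy-5,5-dimethoxy-3-methylpentyl]oxy}-6,8-dimethoxy-2H-chromen-2-one (diol acetal, not isolated) | COc1cc2ccc(=O)oc2c(OC)c1OC[C@H](O)[C@](C)(O)CC(OC)OC | intermediate
9 | (3R,4S)-5-[(6,8-dimethoxy-2-oxo-2H-chromen-7-yl)oxy]-3,4-dihydroxy-3-methylpentanal (dihydroxy aldehyde, not isolated) | COc1cc2ccc(=O)oc2c(OC)c1OC[C@H](O)[C@](C)(O)CC=O | intermediate
10 | 7-{[(2S,3R)-3,5-dihydroxy-3-methyloxolan-2-yl]methoxy}-6,8-dimethoxy-2H-chromen-2-one (both anomers) | COc1cc2ccc(=O)oc2c(OC)c1OC[C@@H]1OC(O)C[C@@]1(C)O | intermediate
11 | (4R,5S)-5-{[(6,8-dimethoxy-2-oxo-2H-chromen-7-yl)oxy]methyl}-4-hydroxy-4-methyloxolan-2-yl acetate (both anomers) | COc1cc2ccc(=O)oc2c(OC)c1OC[C@@H]1OC(OC(C)=O)C[C@@]1(C)O | intermediate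
12 | potassium trifluoro(2-methylprop-1-en-1-yl)borate | [K+].CC(C)=C[B-](F)(F)F | starting material
13 | (2S,3R)-2-{[(6,8-dimethoxy-2-oxo-2H-chromen-7-yl)oxy]methyl}-3-hydroxy-3-methyl-3,4-dihydro-2H-furan-1-ium (oxocarbenium ion, not isolated) | COc1cc2ccc(=O)oc2c(OC)c1OC[C@@H]1[O+]=CC[C@@]1(C)O | intermediate
14 | 7-{[(2S,3R,5R)-3-hydroxy-3-methyl-5-(2-methylprop-1-en-1-yl)oxolan-2-yl]methoxy}-6,8-dimethoxy-2H-chromen-2-one | COc1cc2ccc(=O)oc2c(OC)c1OC[C@@H]1O[C@@H](C=C(C)C)C[C@@]1(C)O | target

## Step count and least certain steps

Total step count: 7. Longest linear sequence: 7 steps (1 → 14); 6 and 12 enter as purchased materials in steps 4 and 7.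

**Step 7 (key step).** Three things are most likely to go wrong.
- Face selectivity at C5 may be insufficient, because a planar alkenyl nucleophile is less discriminating than the allylsilanes on which the inside-attack model rests. The C5 configuration could also be lost by Lewis-acid re-ionization of the newly formed allylic C5–O1 bond.
- The oxocarbenium ion may lose a proton from C4 and then water, which would aromatize the ring.
- The alkenylborane may undergo protodeboronation before transfer.

The fallback sets out from 11 and returns to the route at 14. Allylation of 11 with allyltrimethylsilane and BF3·OEt2 (CH2Cl2, −78 °C), the nucleophile for which attack cis to a C3 oxygen is best established, should give the allyl oxolane 7-{[(2S,3R,5S)-3-hydroxy-3-methyl-5-(prop-2-en-1-yl)oxolan-2-yl]methoxy}-6,8-dimethoxy-2H-chromen-2-one F1. Isomerization of the terminal alkene with RuHCl(CO)(PPh3)3 (toluene, 80 °C) should give the propenyl oxolane 7-{[(2S,3R,5R)-3-hydroxy-3-methyl-5-[(1E)-prop-1-en-1-yl]oxolan-2-yl]methoxy}-6,8-dimethoxy-2H-chromen-2-one F2. Cross-metathesis of F2 with 2-methyl-2-butene (second-generation Grubbs catalyst, 40 °C) would then deliver 14 without any Lewis acid after the alkene is in place.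

**Step 5.** The hydrated C5 aldehyde may open the epoxide at C2 in competition with water at C3, which would lead into the enantiomeric diol series and erode the optical purity. Partial ionization at C3 would cause loss of stereospecificity there, and the β-hydroxy aldehyde may dehydrate. The fallback sets out from 7 and returns at 10. Treatment of 7 with acetone and catalytic BF3·OEt2 (0 °C, anhydrous) should convert the epoxide, with inversion at C3 and retention at C2, into the acetonide 7-{[(4S,5R)-5-(2,2-dimethoxyethyl)-2,2,5-trimethyl-1,3-dioxolan-4-yl]methoxy}-6,8-dimethoxy-2H-chromen-2-one F3, under conditions in which no hydrated aldehyde exists. Aqueous acid (dilute HCl, THF, rt) then cleaves both acetals of F3 and gives 10.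

**Step 4.** Oxyphosphonium formation may be slow with a phenol flanked by two methoxy groups, so that alkylation of the reduced azodicarboxylate or opening of the epoxide takes over. The fallback sets out from 5 and returns at 7. Sulfonylation (TsCl, Et3N, CH2Cl2, 0 °C) should give the tosylate [(2S,3S)-3-(2,2-dimethoxyethyl)-3-methyloxiran-2-yl]methyl 4-methylbenzenesulfonate F4, which is displaced at C1 by the caesium phenoxide of 6 (Cs2CO3, DMF, 50 °C) in a Williamson etherification to give 7.

**Step 6.** The tertiary hydroxyl may be acylated as well, or the anomeric acetate may ionize and eliminate during isolation. The fallback sets out from 10 and returns at 14. Fischer glycosidation (MeOH, pyridinium p-toluenesulfonate, rt) should give the methyl furanoside 7-{[(2S,3R)-3-hydroxy-5-methoxy-3-methyloxolan-2-yl]methoxy}-6,8-dimethoxy-2H-chromen-2-one F5, a stable mixed acetal. F5 is ionized in place of 11 under the conditions of step 7 (12, BF3·OEt2, CH2Cl2–MeCN, −20 → 0 °C) and gives 14.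

## Further compounds

F1 | step 7 | 7-{[(2S,3R,5S)-3-hydroxy-3-methyl-5-(prop-2-en-1-yl)oxolan-2-yl]methoxy}-6,8-dimethoxy-2H-chromen-2-one | COc1cc2ccc(=O)oc2c(OC)c1OC[C@@H]1O[C@@H](CC=C)C[C@@]1(C)O
F2 | step 7 | 7-{[(2S,3R,5R)-3-hydroxy-3-methyl-5-[(1E)-prop-1-en-1-yl]oxolan-2-yl]methoxy}-6,8-dimethoxy-2H-chromen-2-one | COc1cc2ccc(=O)oc2c(OC)c1OC[C@@H]1O[C@@H](/C=C/C)C[C@@]1(C)O
F3 | step 5 | 7-{[(4S,5R)-5-(2,2-dimethoxyethyl)-2,2,5-trimethyl-1,3-dioxolan-4-yl]methoxy}-6,8-dimethoxy-2H-chromen-2-one | COc1cc2ccc(=O)oc2c(OC)c1OC[C@@H]1OC(C)(C)O[C@]1(C)CC(OC)OC
F4 | step 4 | [(2S,3S)-3-(2,2-dimethoxyethyl)-3-methyloxiran-2-yl]methyl 4-methylbenzenesulfonate | Cc1ccc(cc1)S(=O)(=O)OC[C@@H]1O[C@@]1(C)CC(OC)OC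
F5 | step 6 | 7-{[(2S,3R)-3-hydroxy-5-methoxy-3-methyloxolan-2-yl]methoxy}-6,8-dimethoxy-2H-chromen-2-one (both anomers) | COc1cc2ccc(=O)oc2c(OC)c1OC[C@@H]1OC(OC)C[C@@]1(C)O
A1 | alternative 1 | (2S,3R,5R)-2-(hydroxymethyl)-3-methyl-5-(2-methylprop-1-en-1-yl)oxolan-3-ol | OC[C@@H]1O[C@@H](C=C(C)C)C[C@@]1(C)O
A2 | alternative 1 | [(2R,3R)-3-[(2R)-2-hydroxy-4-methylpent-3-en-1-yl]-3-methyloxiran-2-yl]methanol | OC[C@H]1O[C@]1(C)C[C@@H](O)C=C(C)C
A3 | alternative 1 | (2E,5R)-3,7-dimethylocta-2,6-diene-1,5-diol | OC/C=C(\C)C[C@@H](O)C=C(C)C
A4 | alternative 2 | (3E,6R,7S)-8-[(6,8-dimethoxy-2-oxo-2H-chromen-7-yl)oxy]-6,7-dihydroxy-2,6-dimethyloct-3-en-2-yl methyl carbonate | COc1cc2ccc(=O)oc2c(OC)c1OC[C@H](O)[C@](C)(O)C/C=C/C(C)(C)OC(=O)OC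
A5 | alternative 3 | (3R,5R)-3,7-dimethylocta-1,6-diene-3,5-diol | C=C[C@](C)(O)C[C@@H](O)C=C(C)C
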